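**Retrosynthetic overview**

1. Feature: in the pyran ring (ring C), C3 lies between two methylene carbons, C2 (bonded to O1) and C4 (bonded to C4a of ring A). With a second CH2OH in place of H-3 it becomes a prochiral quaternary carbon whose two hydroxymethyl arms are enantiotopic towards a bromide at C8a.
2. Key disconnection O1–C8a: a chiral copper catalyst arylates one arm of a 2-aryl-2-(2-bromobenzyl)propane-1,3-diol and closes ring C, the only ring made (rings A and B are bought as arenes). The spare arm is then oxidised to CHO and expelled as CO with retention, leaving H-3.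
3. The diol comes from dimethyl malonate: C3–C1′ by palladium-catalysed arylation with the ring B bromide, C3–C4 by alkylation with the ring A benzyl bromide, then LiAlH4.
4. Both 1,1-dimethylallyl groups (C6 and C5′) come from aromatic Claisen rearrangement of prenyl ethers of 2-bromo-4-hydroxybenzaldehyde and 4-bromoresorcinol.
5. The three phenols travel as methoxymethyl (MOM) ethers, which are small enough beside the tert-alkyl groups and cannot migrate to the alkoxide arms; they are freed in the last step.

Key step: step 12

Assumption: which antipode of the chiral diamine steers ring closure to the 3R series is not predicted here; both antipodes are accessible, and the one that delivers the R-configured (chroman-3-yl)methanol is used (to be confirmed by the optical rotation of the final product).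

**Route**

Step 1
Reactants: 1 2-bromo-4-hydroxybenzaldehyde; 2 prenyl bromide
Product: 3 2-bromo-4-[(3-methylbut-2-en-1-yl)oxy]benzaldehyde
Conditions: K2CO3, DMF, rt
Reagents that add atoms: prenyl bromide (compound 2), CC(C)=CCBr
Why: Williamson ether synthesis; the acidic para-formyl phenoxide should attack the primary carbon of prenyl bromide (SN2), with aldehyde and aryl bromide untouched.

Step 2
Reactants: 3 2-bromo-4-[(3-methylbut-2-en-1-yl)oxy]benzaldehyde
Product: 5 2-bromo-4-hydroxy-5-(2-methylbut-3-en-2-yl)benzaldehyde, via Claisen ortho-dienone 4 (not isolated)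
Conditions: PhNEt2, 190 °C, sealed tube, Ar
Reagents that add atoms: none
Why: Aromatic Claisen rearrangement; the [3,3]-shift should join the tertiary prenyl terminus to C5, the ortho position not flanked by bromine (a dienone formed at crowded C3 can revert because the para position is blocked), and tautomerisation of dienone 4 gives the 1,1-dimethylallyl phenol, with short heating under argon to limit abnormal Claisen isomerisation and cyclisation.

Step 3
Reactants: 5 2-bromo-4-hydroxy-5-(2-methylbut-3-en-2-yl)benzaldehyde
Product: 6 2-bromo-4-(methoxymethoxy)-5-(2-methylbut-3-en-2-yl)benzaldehyde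
Conditions: MOMCl, K2CO3, acetone, rt
Reagents that add atoms: chloromethyl methyl ether (MOMCl), COCCl
Why: O-alkylation of the acidic para-formyl phenoxide by the reactive α-chloro ether (MOM ether formation); the small acetal group should fit beside the tert-alkyl substituent where a bulky silyl group would not.

Step 4
Reactants: 6 2-bromo-4-(methoxymethoxy)-5-(2-methylbut-3-en-2-yl)benzaldehyde
Product: 7 [2-bromo-4-(methoxymethoxy)-5-(2-methylbut-3-en-2-yl)phenyl]methanol
Conditions: NaBH4, MeOH, 0 °C
Reagents that add atoms: none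
Why: Borohydride reduction of the aldehyde; aryl bromide, vinyl group and acetal are inert to NaBH4.

Step 5
Reactants: 7 [2-bromo-4-(methoxymethoxy)-5-(2-methylbut-3-en-2-yl)phenyl]methanol
Product: 8 1-bromo-2-(bromomethyl)-5-(methoxymethoxy)-4-(2-methylbut-3-en-2-yl)benzene
Conditions: CBr4, PPh3, CH2Cl2, 0 °C
Reagents that add atoms: tetrabromomethane, BrC(Br)(Br)Br
Why: Appel reaction; the neutral conditions should spare the MOM ether and the vinyl group, and the electron-rich benzylic bromide is used crude in step 10.

Step 6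
Reactants: 9 4-bromoresorcinol; 2 prenyl bromide
Product: 10 2-bromo-5-[(3-methylbut-2-en-1-yl)oxy]phenol
Conditions: 2 (0.95 equiv), K2CO3 (1.0 equiv), acetone, rt
Reagents that add atoms: prenyl bromide (compound 2), CC(C)=CCBr
Why: Williamson ether synthesis; mono-alkylation should occur at the hydroxyl para to bromine, which is unhindered and gives the more nucleophilic phenoxide, whereas the hydroxyl ortho to bromine is shielded and inductively deactivated (a slight deficit of prenyl bromide limits bis-alkylation, and the minor isomer and bis-ether are removed by chromatography).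

Step 7
Reactants: 10 2-bromo-5-[(3-methylbut-2-en-1-yl)oxy]phenol
Product: 12 4-bromo-6-(2-methylbut-3-en-2-yl)benzene-1,3-diol, via Claisen ortho-dienone 11 (not isolated)
Conditions: PhNEt2, 185 °C, sealed tube, Ar
Reagents that add atoms: none
Why: Aromatic Claisen rearrangement; the tertiary prenyl terminus should go to the ortho position para to the free hydroxyl and not to the crowded position between the two oxygens, in line with the preference of meta-donor-substituted aryl allyl ethers, and dienone 11 then tautomerises.

Step 8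
Reactants: 12 4-bromo-6-(2-methylbut-3-en-2-yl)benzene-1,3-diol
Product: 13 1-bromo-2,4-bis(methoxymethoxy)-5-(2-methylbut-3-en-2-yl)benzene
Conditions: NaH, MOMCl, DMF, 0 °C → rt
Reagents that add atoms: chloromethyl methyl ether (MOMCl), COCCl
Why: Double O-alkylation of the bis-phenoxide (MOM ether formation); the sodium phenoxides should react even at the hydroxyl next to the tert-alkyl group.

Step 9
Reactants: 13 1-bromo-2,4-bis(methoxymethoxy)-5-(2-methylbut-3-en-2-yl)benzene; 14 dimethyl malonate
Product: 15 dimethyl 2-[2,4-bis(methoxymethoxy)-5-(2-methylbut-3-en-2-yl)phenyl]propanedioate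
Conditions: Pd(dba)2 (3 mol %), P(t-Bu)3·HBF4 (6 mol %), K3PO4, toluene, 75 °C
Reagents that add atoms: dimethyl malonate (compound 14), COC(=O)CC(=O)OC
Why: Palladium-catalysed α-arylation of a malonate enolate; zerovalent palladium with the bulky electron-rich phosphine should insert into the electron-rich ortho-alkoxy aryl bromide (a substrate class beyond the copper-mediated variant), and the step is placed before the ring A aryl bromide enters the molecule.

Step 10
Reactants: 15 dimethyl 2-[2,4-bis(methoxymethoxy)-5-(2-methylbut-3-en-2-yl)phenyl]propanedioate; 8 1-bromo-2-(bromomethyl)-5-(methoxymethoxy)-4-(2-methylbut-3-en-2-yl)benzene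
Product: 16 dimethyl 2-[2,4-bis(methoxymethoxy)-5-(2-methylbut-3-en-2-yl)phenyl]-2-{[2-bromo-4-(methoxymethoxy)-5-(2-methylbut-3-en-2-yl)phenyl]methyl}propanedioate
Conditions: NaH, THF–DMF, 0 °C; then 8, rt
Reagents that add atoms: none
Why: Malonate alkylation (SN2); the stabilised arylmalonate anion should displace the reactive benzylic bromide and create the quaternary carbon, the aryl bromide being inert.

Step 11
Reactants: 16 dimethyl 2-[2,4-bis(methoxymethoxy)-5-(2-methylbut-3-en-2-yl)phenyl]-2-{[2-bromo-4-(methoxymethoxy)-5-(2-methylbut-3-en-2-yl)phenyl]methyl}propanedioate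
Product: 17 2-[2,4-bis(methoxymethoxy)-5-(2-methylbut-3-en-2-yl)phenyl]-2-{[2-bromo-4-(methoxymethoxy)-5-(2-methylbut-3-en-2-yl)phenyl]methyl}propane-1,3-diol
Conditions: LiAlH4, THF, 0 °C → rt
Reagents that add atoms: none
Why: Hydride reduction of both esters to the prochiral 1,3-diol; at or below room temperature the aryl bromide, vinyl groups and MOM ethers should survive, and the non-enolisable quaternary malonate cannot be deprotonated.

Step 12
Reactants: 17 2-[2,4-bis(methoxymethoxy)-5-(2-methylbut-3-en-2-yl)phenyl]-2-{[2-bromo-4-(methoxymethoxy)-5-(2-methylbut-3-en-2-yl)phenyl]methyl}propane-1,3-diol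
Product: 18 [(3R)-3-[2,4-bis(methoxymethoxy)-5-(2-methylbut-3-en-2-yl)phenyl]-7-(methoxymethoxy)-6-(2-methylbut-3-en-2-yl)-3,4-dihydro-2H-chromen-3-yl]methanol
Conditions: CuI (10 mol %), C2-symmetric chiral 1,2-diamine (N,N′-dimethyl-1,2-diphenylethane-1,2-diamine, chosen antipode, 20 mol %), Cs2CO3, MeCN (0.03 M), 25–40 °C, Ar
Reagents that add atoms: none
Why: The diamine-ligated CuI, with Cs2CO3 as base, should bind one hydroxymethyl group of 17 as a monovalent copper alkoxide, insert into the C8a–Br bond and form O1–C8a by C–O reductive elimination. The closest known reaction type is the Ullmann-type copper/diamine-catalysed intramolecular O-arylation of aliphatic alcohols in its enantioselective desymmetrising form, established for 2,2-disubstituted 2-(2-bromobenzyl)propane-1,3-diols giving (chroman-3-yl)methanols with a quaternary C3. Ring C closes in a 6-exo mode, the alkoxide oxygen attacking ring carbon C8a while bromide leaves outside the new ring, and either arm can give only this ring size. The quaternary stereocentre C3 arises from the choice between the two enantiotopic CH2OH arms and is controlled by the chiral diamine on copper (catalyst control, ligand antipode chosen for the 3R series). The step needs enantiotopic-group selectivity and chemoselectivity for alkoxide arylation; the substrate secures the latter because all phenols are non-migrating MOM ethers and only one aryl bromide is present, so a second arylation is impossible.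

Step 13
Reactants: 18 [(3R)-3-[2,4-bis(methoxymethoxy)-5-(2-methylbut-3-en-2-yl)phenyl]-7-(methoxymethoxy)-6-(2-methylbut-3-en-2-yl)-3,4-dihydro-2H-chromen-3-yl]methanol
Product: 19 (3S)-3-[2,4-bis(methoxymethoxy)-5-(2-methylbut-3-en-2-yl)phenyl]-7-(methoxymethoxy)-6-(2-methylbut-3-en-2-yl)-3,4-dihydro-2H-chromene-3-carbaldehyde
Conditions: Dess–Martin periodinane, CH2Cl2, 0 °C → rt
Reagents that add atoms: none
Why: Dess–Martin oxidation of the neopentyl primary alcohol; the aldehyde sits on a quaternary carbon and cannot enolise, so C3 keeps its configuration (the descriptor changes from R to S only because CHO outranks C2).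

Step 14
Reactants: 19 (3S)-3-[2,4-bis(methoxymethoxy)-5-(2-methylbut-3-en-2-yl)phenyl]-7-(methoxymethoxy)-6-(2-methylbut-3-en-2-yl)-3,4-dihydro-2H-chromene-3-carbaldehyde
Product: 20 (3R)-3-[2,4-bis(methoxymethoxy)-5-(2-methylbut-3-en-2-yl)phenyl]-7-(methoxymethoxy)-6-(2-methylbut-3-en-2-yl)-3,4-dihydro-2H-chromene
Conditions: RhCl(PPh3)3 (1.2 equiv), PhCN, 140 °C, Ar
Reagents that add atoms: none
Why: Tsuji–Wilkinson decarbonylation; monovalent rhodium should insert into the formyl C–H bond, extrude CO by retro-migratory insertion and release the C3–H bond by reductive elimination, each with retention (known for α-aryl α-quaternary aldehydes), so H-3 takes the place of the formyl group and gives the 3R configuration, while the vinyl groups have no allylic hydrogen to isomerise.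

Step 15
Reactants: 20 (3R)-3-[2,4-bis(methoxymethoxy)-5-(2-methylbut-3-en-2-yl)phenyl]-7-(methoxymethoxy)-6-(2-methylbut-3-en-2-yl)-3,4-dihydro-2H-chromene
Product: 21 Manuifolin E
Conditions: 3 M HCl, MeOH–THF, 45 °C
Reagents that add atoms: none
Why: Acid-catalysed acetal cleavage of the three MOM ethers, methanol carrying off the formaldehyde unit as dimethoxymethane; dilute methanolic acid should not protonate the monosubstituted vinyl groups, and C3 has no acidifying neighbour, so the stereocentre is untouched.

**Compound list**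

1 | 2-bromo-4-hydroxybenzaldehyde | O=Cc1ccc(O)cc1Br | starting material
2 | prenyl bromide (1-bromo-3-methylbut-2-ene) | CC(C)=CCBr | starting material
3 | 2-bromo-4-[(3-methylbut-2-en-1-yl)oxy]benzaldehyde | O=Cc1ccc(OCC=C(C)C)cc1Br | intermediate
4 | 6-bromo-3-(2-methylbut-3-en-2-yl)-4-oxocyclohexa-1,5-diene-1-carbaldehyde (Claisen ortho-dienone, racemic) | O=CC1=CC(C(C)(C)C=C)C(=O)C=C1Br | intermediate (not isolated)
5 | 2-bromo-4-hydroxy-5-(2-methylbut-3-en-2-yl)benzaldehyde | O=Cc1cc(C(C)(C)C=C)c(O)cc1Br | intermediate
6 | 2-bromo-4-(methoxymethoxy)-5-(2-methylbut-3-en-2-yl)benzaldehyde | O=Cc1cc(C(C)(C)C=C)c(OCOC)cc1Br | intermediate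
7 | [2-bromo-4-(methoxymethoxy)-5-(2-methylbut-3-en-2-yl)phenyl]methanol | OCc1cc(C(C)(C)C=C)c(OCOC)cc1Br | intermediate
8 | 1-bromo-2-(bromomethyl)-5-(methoxymethoxy)-4-(2-methylbut-3-en-2-yl)benzene | BrCc1cc(C(C)(C)C=C)c(OCOC)cc1Br | intermediate
9 | 4-bromoresorcinol (4-bromobenzene-1,3-diol) | Oc1ccc(Br)c(O)c1 | starting material
10 | 2-bromo-5-[(3-methylbut-2-en-1-yl)oxy]phenol | Oc1cc(OCC=C(C)C)ccc1Br | intermediate
11 | 4-bromo-3-hydroxy-6-(2-methylbut-3-en-2-yl)cyclohexa-2,4-dien-1-one (Claisen ortho-dienone, racemic) | OC1=CC(=O)C(C(C)(C)C=C)C=C1Br | intermediate (not isolated)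
12 | 4-bromo-6-(2-methylbut-3-en-2-yl)benzene-1,3-diol | Oc1cc(O)c(C(C)(C)C=C)cc1Br | intermediate
13 | 1-bromo-2,4-bis(methoxymethoxy)-5-(2-methylbut-3-en-2-yl)benzene | COCOc1cc(OCOC)c(C(C)(C)C=C)cc1Br | intermediate
14 | dimethyl malonate | COC(=O)CC(=O)OC | starting material
15 | dimethyl 2-[2,4-bis(methoxymethoxy)-5-(2-methylbut-3-en-2-yl)phenyl]propanedioate | COC(=O)C(C(=O)OC)c1cc(C(C)(C)C=C)c(OCOC)cc1OCOC | intermediate
16 | dimethyl 2-[2,4-bis(methoxymethoxy)-5-(2-methylbut-3-en-2-yl)phenyl]-2-{[2-bromo-4-(methoxymethoxy)-5-(2-methylbut-3-en-2-yl)phenyl]methyl}propanedioate | COC(=O)C(Cc1cc(C(C)(C)C=C)c(OCOC)cc1Br)(C(=O)OC)c1cc(C(C)(C)C=C)c(OCOC)cc1OCOC | intermediate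
17 | 2-[2,4-bis(methoxymethoxy)-5-(2-methylbut-3-en-2-yl)phenyl]-2-{[2-bromo-4-(methoxymethoxy)-5-(2-methylbut-3-en-2-yl)phenyl]methyl}propane-1,3-diol (key-step precursor) | OCC(CO)(Cc1cc(C(C)(C)C=C)c(OCOC)cc1Br)c1cc(C(C)(C)C=C)c(OCOC)cc1OCOC | intermediate
18 | [(3R)-3-[2,4-bis(methoxymethoxy)-5-(2-methylbut-3-en-2-yl)phenyl]-7-(methoxymethoxy)-6-(2-methylbut-3-en-2-yl)-3,4-dihydro-2H-chromen-3-yl]methanol (key-step product) | C=CC(C)(C)c1cc2c(cc1OCOC)OC[C@@](CO)(c1cc(C(C)(C)C=C)c(OCOC)cc1OCOC)C2 | intermediate
19 | (3S)-3-[2,4-bis(methoxymethoxy)-5-(2-methylbut-3-en-2-yl)phenyl]-7-(methoxymethoxy)-6-(2-methylbut-3-en-2-yl)-3,4-dihydro-2H-chromene-3-carbaldehyde | C=CC(C)(C)c1cc2c(cc1OCOC)OC[C@@](C=O)(c1cc(C(C)(C)C=C)c(OCOC)cc1OCOC)C2 | intermediate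
20 | (3R)-3-[2,4-bis(methoxymethoxy)-5-(2-methylbut-3-en-2-yl)phenyl]-7-(methoxymethoxy)-6-(2-methylbut-3-en-2-yl)-3,4-dihydro-2H-chromene (tris-MOM ether of the target) | C=CC(C)(C)c1cc2c(cc1OCOC)OC[C@@H](c1cc(C(C)(C)C=C)c(OCOC)cc1OCOC)C2 | intermediate
21 | Manuifolin E, 4-[(3R)-7-hydroxy-6-(2-methylbut-3-en-2-yl)-3,4-dihydro-2H-chromen-3-yl]-6-(2-methylbut-3-en-2-yl)benzene-1,3-diol | C=CC(C)(C)c1cc2c(cc1O)OC[C@@H](c1cc(C(C)(C)C=C)c(O)cc1O)C2 | target

**Step count and risks**

Total step count: 15. Longest linear sequence: 11 steps (steps 1–5, then 10–15, from 2-bromo-4-hydroxybenzaldehyde); the ring B branch (steps 6–9) joins at step 10.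

Steps most likely to fail:

1. Step 12. Insertion of copper into the electron-rich C8a–Br bond may be slow, and discrimination between the two enantiotopic hydroxymethyl arms beside the bulky ortho-substituted ring B may be weak, so the ring could close sluggishly or with low enantiomeric purity. Fallback (resolution in place of asymmetric catalysis), setting out from 17 and returning at 18: ring closure of 17 with CuI and the achiral ligand 1,10-phenanthroline (Cs2CO3, toluene, 90 °C) should give the racemic (chroman-3-yl)methanol F1. Esterification with (S)-2-methoxy-2-phenylacetic acid (DCC, DMAP, CH2Cl2) should give two diastereomeric esters, to be separated by chromatography or crystallisation and assigned by crystallography. The (S)-O-methylmandelate of the 3R-series alcohol F2 is kept, and methanolysis (K2CO3, MeOH) should release 18.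

2. Step 14. Insertion of rhodium into the formyl C–H bond of the crowded neopentyl-type aldehyde may be slow, and after loss of CO the tertiary alkylrhodium hydride may undergo β-hydride elimination towards C2 or C4 instead of C–H reductive elimination. Fallback (auxiliary-controlled alkylation that sets C3 directly as a tertiary centre, so that no carbon has to be excised), setting out from 15 and 8 and returning at 20: saponification of 15 (LiOH, THF–H2O) followed by acidification and warming should give, after decarboxylation, the arylacetic acid F3. Activation with pivaloyl chloride and Et3N and acylation of lithiated (R)-4-benzyl-1,3-oxazolidin-2-one should give the N-acyl oxazolidinone F4. Evans alkylation of its sodium enolate (NaN(SiMe3)2, THF, −78 °C) with 8 should give the (2R)-alkylated imide F5, the benzyl bromide entering anti to the auxiliary benzyl group. LiBH4 (THF–H2O, 0 °C) should release the (2R)-2-aryl-3-(2-bromoaryl)propan-1-ol F6, and copper-catalysed intramolecular O-arylation (CuI, 1,10-phenanthroline, Cs2CO3, toluene, 110 °C) should close ring C to give 20.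

3. Step 2. At the temperature of the rearrangement the prenyl group may be lost, some migration may go to C3 next to bromine, and the first-formed ortho-(1,1-dimethylallyl)phenol may isomerise further (abnormal Claisen) or cyclise onto its vinyl group; step 7 shares this hazard in milder form. Fallback (cross-coupling in place of the sigmatropic shift), setting out from 1 and returning at 6: iodination of 1 ortho to the hydroxyl (N-iodosuccinimide, MeCN, rt) should give 2-bromo-4-hydroxy-5-iodobenzaldehyde F7. MOM protection (MOMCl, K2CO3, acetone) should give 2-bromo-5-iodo-4-(methoxymethoxy)benzaldehyde F8. A branched-selective (γ-selective) Suzuki–Miyaura coupling with 3,3-dimethylallylboronic acid pinacol ester at the more reactive C–I bond (Pd(OAc)2, bulky dialkylbiarylphosphine, aqueous K3PO4, THF, 40 °C) should give 6.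

**Further compounds**

F1 | step 12 | racemic [3-[2,4-bis(methoxymethoxy)-5-(2-methylbut-3-en-2-yl)phenyl]-7-(methoxymethoxy)-6-(2-methylbut-3-en-2-yl)-3,4-dihydro-2H-chromen-3-yl]methanol | C=CC(C)(C)c1cc2c(cc1OCOC)OCC(CO)(c1cc(C(C)(C)C=C)c(OCOC)cc1OCOC)C2
F2 | step 12 | (S)-2-methoxy-2-phenylacetate ester of 18 (single diastereomer, C3 configured as in 18) | C=CC(C)(C)c1cc2c(cc1OCOC)OC[C@@](COC(=O)[C@@H](OC)c1ccccc1)(c1cc(C(C)(C)C=C)c(OCOC)cc1OCOC)C2
F3 | step 14 | 2-[2,4-bis(methoxymethoxy)-5-(2-methylbut-3-en-2-yl)phenyl]acetic acid | OC(=O)Cc1cc(C(C)(C)C=C)c(OCOC)cc1OCOC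
F4 | step 14 | (4R)-4-benzyl-3-{[2,4-bis(methoxymethoxy)-5-(2-methylbut-3-en-2-yl)phenyl]acetyl}-1,3-oxazolidin-2-one | O=C(Cc1cc(C(C)(C)C=C)c(OCOC)cc1OCOC)N1C(=O)OC[C@H]1Cc1ccccc1
F5 | step 14 | (4R)-4-benzyl-3-[(2R)-2-[2,4-bis(methoxymethoxy)-5-(2-methylbut-3-en-2-yl)phenyl]-3-[2-bromo-4-(methoxymethoxy)-5-(2-methylbut-3-en-2-yl)phenyl]propanoyl]-1,3-oxazolidin-2-one | O=C([C@H](Cc1cc(C(C)(C)C=C)c(OCOC)cc1Br)c1cc(C(C)(C)C=C)c(OCOC)cc1OCOC)N1C(=O)OC[C@H]1Cc1ccccc1
F6 | step 14 | (2R)-2-[2,4-bis(methoxymethoxy)-5-(2-methylbut-3-en-2-yl)phenyl]-3-[2-bromo-4-(methoxymethoxy)-5-(2-methylbut-3-en-2-yl)phenyl]propan-1-ol | OC[C@@H](c1cc(C(C)(C)C=C)c(OCOC)cc1OCOC)Cc1cc(C(C)(C)C=C)c(OCOC)cc1Br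
F7 | step 2 | 2-bromo-4-hydroxy-5-iodobenzaldehyde | O=Cc1cc(I)c(O)cc1Br
F8 | step 2 | 2-bromo-5-iodo-4-(methoxymethoxy)benzaldehyde | O=Cc1cc(I)c(OCOC)cc1Br
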